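The route rests on cutting C1–C8a and C4–C4a of quinone ring A (C1–C4, C4a, C8a). It exploits the naphthazarin tautomerism: ring B (C4a, C5–C8, C8a) with its two hydroxyl groups is the bis-enol of an ene-dione, so C4a=C8a is the C2=C3 bond of p-benzoquinone in disguise. The C1–C4 partner is a bisketene equivalent, a 3-substituted 2,5-bis(trimethylsilyloxy)furan that already carries the (R)-cyclobutyl angelate. One Diels–Alder reaction makes both bonds. The temporary C1–O–C4 bridge then collapses with loss of hexamethyldisiloxane, and double enolisation delivers the target, redox-neutral and free of phenol protecting groups. The diene stems from a 3-furyl carbinol through singlet oxygen.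

Key step: step 5

Numbering: naphthalene numbering of the target is used throughout (C2 carries the side chain).

The route is written for the BINOL enantiomer whose catalyst delivers the furyl group to the ketone face that leads to the (R) carbinol.

Step 1
Reactants: 1 3-bromofuran; 2 2,2-dimethylcyclobutan-1-one
Product: 5 (1R)-1-(furan-3-yl)-2,2-dimethylcyclobutan-1-ol, via 3-furyllithium 3 (not isolated), via triisopropoxy(furan-3-yl)titanium 4 (not isolated)
Conditions: 1, n-BuLi, Et2O, −78 °C; ClTi(OiPr)3, −78 → 0 °C; then 2, BINOL (10 mol %, the enantiomer that furnishes the (R) carbinol), Ti(OiPr)4 (20 mol %), toluene, 0 °C → rt; aq. NH4Cl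
Reagents that add atoms: none
Why: Catalytic asymmetric 1,2-addition of an aryltitanium reagent to a ketone: the strained and therefore unusually electrophilic cyclobutanone is bound by the chiral complex formed from Ti(OiPr)4 and BINOL, which distinguishes the CMe2 flank from the CH2 flank and so directs the 3-furyl group to one enantiotopic face, setting the (R) carbinol centre.

Step 2
Reactants: 5 (1R)-1-(furan-3-yl)-2,2-dimethylcyclobutan-1-ol; 6 angelic anhydride
Product: 7 (1R)-1-(furan-3-yl)-2,2-dimethylcyclobutyl (2Z)-2-methylbut-2-enoate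
Conditions: n-BuLi (1.05 equiv), THF, −78 °C; 6 (1.3 equiv), −78 → 0 °C; aq. NH4Cl
Reagents that add atoms: none
Why: O-acylation of a preformed lithium alkoxide with a symmetrical anhydride, at low temperature and without a nucleophilic catalyst, avoids the addition–elimination pathway that turns angelates into tiglates and leaves the C–O bond of the stereocentre untouched, so the Z geometry and the (R) configuration are both kept.

Step 3
Reactants: 7 (1R)-1-(furan-3-yl)-2,2-dimethylcyclobutyl (2Z)-2-methylbut-2-enoate
Product: 9 (1R)-1-(2-hydroxy-5-oxo-2,5-dihydrofuran-3-yl)-2,2-dimethylcyclobutyl (2Z)-2-methylbut-2-enoate (lactol epimers), via furan endoperoxide 8 (not isolated)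
Conditions: O2, visible light, tetraphenylporphyrin (cat.), iPr2NEt (2 equiv), CH2Cl2, −78 °C → rt
Reagents that add atoms: dioxygen, O=O
Why: Singlet-oxygen [4+2] photooxygenation of the furan is followed by a base-induced Kornblum–DeLaMare fragmentation in which the hindered amine removes the less shielded bridgehead hydrogen of 8; the electron-poor angelate alkene reacts far more slowly with singlet oxygen than the furan, and the new lactol centre forms as an epimer mixture that step 4 erases.

Step 4
Reactants: 9 (1R)-1-(2-hydroxy-5-oxo-2,5-dihydrofuran-3-yl)-2,2-dimethylcyclobutyl (2Z)-2-methylbut-2-enoate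
Product: 10 (1R)-1-[2,5-bis(trimethylsilyloxy)furan-3-yl]-2,2-dimethylcyclobutyl (2Z)-2-methylbut-2-enoate
Conditions: TMSOTf (2.0 equiv, never in excess), Et3N (4 equiv), Et2O, −78 → 0 °C; pentane, decant from Et3NH·OTf, concentrate under Ar; used at once
Reagents that add atoms: trimethylsilyl trifluoromethanesulfonate (TMSOTf), C[Si](C)(C)OS(=O)(=O)C(F)(F)F
Why: Silylation of the lactol OH and soft enolisation (silyl triflate/tertiary amine) of the butenolide with loss of H-5 give the aromatic 2,5-bis(silyloxy)furan from both lactol epimers, while keeping the triflate limiting and decanting from the ammonium salt leaves no Lewis or Brønsted acid with the ionisable tertiary ester.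

Step 5
Reactants: 10 (1R)-1-[2,5-bis(trimethylsilyloxy)furan-3-yl]-2,2-dimethylcyclobutyl (2Z)-2-methylbut-2-enoate; 11 p-benzoquinone
Product: 14 (1R)-1-(5,8-dihydroxy-1,4-dioxo-1,4-dihydronaphthalen-2-yl)-2,2-dimethylcyclobutyl (2Z)-2-methylbut-2-enoate (target), via oxa-bridged cycloadduct 12 (not isolated), via 4a,8a-dihydrotetraone 13 (not isolated)
Conditions: 10 added slowly to 11 (1.2 equiv), 2,6-di-tert-butylpyridine (0.2 equiv), toluene, −40 °C → rt, dark, Ar; then THF/aq. citrate buffer (pH 4), 0 °C
Reagents that add atoms: none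
Why: The 2,5-bis(silyloxy)furan 10 is a locked s-cis, doubly donor-substituted diene that adds suprafacially across C2=C3 of 11 in a normal-electron-demand Diels–Alder reaction, so C1–C8a and C4–C4a arise in one event and ring A closes by an intermolecular [4+2] cycloaddition (with it the temporary 7-oxabicyclo[2.2.1]heptene ring of 12). The C1–O–C4 bridge of 12 is a double silyl ketal that collapses with loss of hexamethyldisiloxane to the ene-tetraone 13, and double enolisation of C4a–H and C8a–H towards O5 and O8 gives the aromatic, twice hydrogen-bonded naphthazarin, which makes the reversible furan cycloaddition irreversible and keeps the whole step redox-neutral. The closest known reaction type is the Diels–Alder reaction of 2,5-bis(trimethylsilyloxy)furans with electron-poor alkenes, which gives 2,3-disubstituted hydroquinones in the same way. No lasting stereocentre is formed: the four of 12 (C1, C4, C4a, C8a) are erased, so endo/exo and facial selectivity are irrelevant, 11 is symmetric so there is no regiochemical issue, and the (R) carbinol centre is a spectator. The step needs cycloaddition at furan C2/C5 to outrun Mukaiyama–Michael attack from furan C4, electron transfer and a second addition to the product, which the fixed cisoid geometry, the absence of any Lewis acid, the low temperature and the slow addition of 10 to excess 11 secure. It also needs the tertiary angelate next to the electron-rich furan to stay, which rests on non-polar, buffered, acid-free conditions under which an unactivated carboxylate does not ionise from a cyclobutyl carbon.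

Compound list
1 | 3-bromofuran | Brc1ccoc1 | starting material
2 | 2,2-dimethylcyclobutan-1-one | CC1(C)CCC1=O | starting material
3 | 3-furyllithium | [Li]c1ccoc1 | intermediate
4 | triisopropoxy(furan-3-yl)titanium | CC(C)O[Ti](OC(C)C)(OC(C)C)c1ccoc1 | intermediate
5 | (1R)-1-(furan-3-yl)-2,2-dimethylcyclobutan-1-ol | O[C@]1(c2ccoc2)CCC1(C)C | intermediate
6 | angelic anhydride, (2Z)-2-methylbut-2-enoic anhydride | C/C=C(/C)C(=O)OC(=O)/C(C)=C\C | starting material
7 | (1R)-1-(furan-3-yl)-2,2-dimethylcyclobutyl (2Z)-2-methylbut-2-enoate | C/C=C(/C)C(=O)O[C@]1(c2ccoc2)CCC1(C)C | intermediate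
8 | (1R)-1-(2,3,7-trioxabicyclo[2.2.1]hept-5-en-5-yl)-2,2-dimethylcyclobutyl (2Z)-2-methylbut-2-enoate (furan endoperoxide) | C/C=C(/C)C(=O)O[C@]1(C2=CC3OOC2O3)CCC1(C)C | intermediate
9 | (1R)-1-(2-hydroxy-5-oxo-2,5-dihydrofuran-3-yl)-2,2-dimethylcyclobutyl (2Z)-2-methylbut-2-enoate (lactol epimers) | C/C=C(/C)C(=O)O[C@]1(C2=CC(=O)OC2O)CCC1(C)C | intermediate
10 | (1R)-1-[2,5-bis(trimethylsilyloxy)furan-3-yl]-2,2-dimethylcyclobutyl (2Z)-2-methylbut-2-enoate | C/C=C(/C)C(=O)O[C@]1(c2cc(O[Si](C)(C)C)oc2O[Si](C)(C)C)CCC1(C)C | intermediate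
11 | p-benzoquinone | O=C1C=CC(=O)C=C1 | starting material
12 | (1R)-1-[5,8-dioxo-1,4-bis(trimethylsilyloxy)-1,4,4a,5,8,8a-hexahydro-1,4-epoxynaphthalen-2-yl]-2,2-dimethylcyclobutyl (2Z)-2-methylbut-2-enoate (ring stereocentres transient, undefined) | C/C=C(/C)C(=O)O[C@]1(C2=CC3(O[Si](C)(C)C)OC2(O[Si](C)(C)C)C2C3C(=O)C=CC2=O)CCC1(C)C | intermediate
13 | (1R)-1-(1,4,5,8-tetraoxo-1,4,4a,5,8,8a-hexahydronaphthalen-2-yl)-2,2-dimethylcyclobutyl (2Z)-2-methylbut-2-enoate | C/C=C(/C)C(=O)O[C@]1(C2=CC(=O)C3C(C2=O)C(=O)C=CC3=O)CCC1(C)C | intermediate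
14 | (1R)-1-(5,8-dihydroxy-1,4-dioxo-1,4-dihydronaphthalen-2-yl)-2,2-dimethylcyclobutyl (2Z)-2-methylbut-2-enoate | C/C=C(/C)C(=O)O[C@]1(C2=CC(=O)c3c(O)ccc(O)c3C2=O)CCC1(C)C | target

Total step count: 5. Longest linear sequence: 5 steps (from 1 or 2 to 14).

Steps most likely to fail

Step 5 (key step). Three processes may overtake the cycloaddition, which is slowed by the bulky group next to furan C2. They are polar Mukaiyama–Michael attack from the unsubstituted furan carbon, electron transfer from the diene to the quinone, and slow ionisation of the ester.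

The fallback sets out from 9 and comes back at 14.
- The lactol 9 is condensed with PhSO2Na in AcOH to give (1R)-1-[2-(benzenesulfonyl)-5-oxo-2,5-dihydrofuran-3-yl]-2,2-dimethylcyclobutyl (2Z)-2-methylbut-2-enoate F1.
- Its lithium furanolate (LiOtBu, THF, −78 °C) carries the charge on C5, C3 and oxygen, but not on the carbon that bears the side chain, so the angelate is not pushed out.
- The furanolate is combined with 4,4-dimethoxycyclohexa-2,5-dien-1-one in a Hauser–Kraus-type Michael/Dieckmann annulation. The ketal blocks early aromatisation and electron transfer.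
- Loss of sulfinate and methanol closes the same two ring A bonds in one pot and gives (1R)-1-(5-hydroxy-8-methoxy-1,4-dioxo-1,4-dihydronaphthalen-2-yl)-2,2-dimethylcyclobutyl (2Z)-2-methylbut-2-enoate F2.
- BCl3 (CH2Cl2, −78 °C), guided by chelation to the peri carbonyl, removes the methyl ether and gives 14.

Step 4. The silyl triflate may activate the ester carbonyl and so promote loss of the angelate (with erosion of the stereocentre through ion-pair return). Removal of the shielded H-5 may also be slow.

The fallback sets out from 5 and comes back at 14. The ester is postponed, so the oxygen on the cyclobutane is a poorly leaving silyl ether while the furan is electron-rich.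
- Photooxygenation of 5 under the conditions of step 3 gives 5-hydroxy-4-[(1R)-1-hydroxy-2,2-dimethylcyclobutyl]furan-2(5H)-one F3.
- TMSOTf (3 equiv)/Et3N gives [(1R)-1-[2,5-bis(trimethylsilyloxy)furan-3-yl]-2,2-dimethylcyclobutoxy]trimethylsilane F4.
- Cycloaddition with 11 as in step 5, followed by acidic work-up, gives 5,8-dihydroxy-2-[(1R)-1-hydroxy-2,2-dimethylcyclobutyl]naphthalene-1,4-dione F5.
- Exhaustive acylation with 6 and Sc(OTf)3 (cat., MeCN, −20 °C) gives the tris-angelate F6.
- Neutral NH4OAc in aqueous MeOH cleaves only the two aryl esters and gives 14.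

Step 1. Facial selectivity or conversion may be poor, because the ketone is a hindered dialkyl ketone and not an aryl ketone.

The fallback sets out from 1 and 2 and comes back at 5. It replaces asymmetric catalysis by resolution.
- 3 is added directly to 2 (Et2O, −78 °C) to give racemic 1-(furan-3-yl)-2,2-dimethylcyclobutan-1-ol F7.
- KH and (R)-1-(naphthalen-1-yl)ethyl isocyanate give the 1-(furan-3-yl)-2,2-dimethylcyclobutyl N-[(1R)-1-(naphthalen-1-yl)ethyl]carbamates F8 as a pair of diastereomers.
- These are separated by crystallisation or chromatography.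
- The (1R)-1-(furan-3-yl)-2,2-dimethylcyclobutyl N-[(1R)-1-(naphthalen-1-yl)ethyl]carbamate F9 is cleaved with LiAlH4 (THF, 0 °C → rt) to give 5.

Further compounds
F1 | step 5 | (1R)-1-[2-(benzenesulfonyl)-5-oxo-2,5-dihydrofuran-3-yl]-2,2-dimethylcyclobutyl (2Z)-2-methylbut-2-enoate | C/C=C(/C)C(=O)O[C@]1(C2=CC(=O)OC2S(=O)(=O)c2ccccc2)CCC1(C)C
F2 | step 5 | (1R)-1-(5-hydroxy-8-methoxy-1,4-dioxo-1,4-dihydronaphthalen-2-yl)-2,2-dimethylcyclobutyl (2Z)-2-methylbut-2-enoate | C/C=C(/C)C(=O)O[C@]1(C2=CC(=O)c3c(O)ccc(OC)c3C2=O)CCC1(C)C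
F3 | step 4 | 5-hydroxy-4-[(1R)-1-hydroxy-2,2-dimethylcyclobutyl]furan-2(5H)-one | O[C@]1(C2=CC(=O)OC2O)CCC1(C)C
F4 | step 4 | [(1R)-1-[2,5-bis(trimethylsilyloxy)furan-3-yl]-2,2-dimethylcyclobutoxy]trimethylsilane | C[Si](C)(C)O[C@]1(c2cc(O[Si](C)(C)C)oc2O[Si](C)(C)C)CCC1(C)C
F5 | step 4 | 5,8-dihydroxy-2-[(1R)-1-hydroxy-2,2-dimethylcyclobutyl]naphthalene-1,4-dione | O[C@]1(C2=CC(=O)c3c(O)ccc(O)c3C2=O)CCC1(C)C
F6 | step 4 | tris-angelate of F5 (tertiary ester and both aryl esters) | C/C=C(/C)C(=O)O[C@]1(C2=CC(=O)c3c(OC(=O)/C(C)=C\C)ccc(OC(=O)/C(C)=C\C)c3C2=O)CCC1(C)C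
F7 | step 1 | racemic 1-(furan-3-yl)-2,2-dimethylcyclobutan-1-ol | OC1(c2ccoc2)CCC1(C)C
F8 | step 1 | 1-(furan-3-yl)-2,2-dimethylcyclobutyl N-[(1R)-1-(naphthalen-1-yl)ethyl]carbamate (both epimers at the cyclobutyl carbon) | C[C@@H](NC(=O)OC1(c2ccoc2)CCC1(C)C)c1cccc2ccccc12
F9 | step 1 | (1R)-1-(furan-3-yl)-2,2-dimethylcyclobutyl N-[(1R)-1-(naphthalen-1-yl)ethyl]carbamate | C[C@@H](NC(=O)O[C@]1(c2ccoc2)CCC1(C)C)c1cccc2ccccc12
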